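Atom labels used throughout: oxolane O1, C2–C5. C7' is the exocyclic benzylic CH2 on C4. Ring A is the 4-oxy-3-methoxyphenyl group on C2. Ring B is the 4-oxy-3,5-dimethoxyphenyl group on C7'.

## The problem

Compound 14 is a 2,3,4-trisubstituted oxolane: C2 carries ring A, C3 a methyl group, C4 the methylene C7' bound to ring B, and C5 is an unsubstituted CH2. The three contiguous stereocentres are (2R,3R,4R), that is all-trans (2,3-trans, 3,4-trans, ring A and the benzyl group 2,4-cis). This is the opposite C3/C4 relationship to the common 3,4-cis furanoid lignans, so methods shaped for those give the wrong diastereomer. C2 and C3 form a carbinol/methyl pair that catalyst-controlled carbonyl addition sets reliably. C4 is the hard centre: its three carbon substituents (C5H2–O, C7'H2–Ar, C3H) are similar in size and it has no neighbouring functional group, so it is best set by C2 and C3 inside a cyclic transition state. Rings A and B are electronically almost alike yet sit in different positions, so each should arrive in its own fragment. The C2–O1 bond is a para-oxygenated benzylic ether: acid ionises it, which epimerises C2 and lets C6' of ring B close a six-membered ring onto C2 (aryltetralin formation), and hydrogenolysis can open it. The free phenols oxidise readily to quinone methides and must stay masked to the end. The enabling feature is the array O1–C5H2–C4(H)–C7'H2–ring B. C5 is bound only to O1 and C4, and C7' is a benzylic CH2, so C7' can be read as a quenched benzylic radical, C4=C7' as a styrene and C5 as an oxygen-bound methyl radical. The C4–C5 bond is then the product of a 5-exo closure of a 2-oxahex-5-enyl radical.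

## Retrosynthesis

**14 ⇒ 13 (two phenolic O–CH2Ph bonds).** The last operation should only unmask the phenols. Benzyl is preferred to its neighbours. Phenolic silyl ethers can migrate to alkoxide 9, allyl ethers would take part in the metathesis and the radical step, and acetal groups need the acid that C2–O1 does not tolerate. Compound 13 holds no oxidisable phenol, and both rings can be bought already benzylated (1, 3). The forward reaction must cleave two aryl benzyl ethers faster than the ring ether.

**13 ⇒ 10 (C4–C5 and C7'–H; key disconnection).**
- Cutting O1–C2 or O1–C5 removes only a C–O bond and leaves the whole triad to be built in the open chain.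
- Cutting C3–C4 gives a radical whose closure is biased to the 3,4-cis series.
- Cutting C2–ring A keeps the ring and forces three separate stereochemical operations.
- Cutting C4–C5 removes the ring, the hard centre C4 and the saturated C7' at once.

Compound 13 goes back through benzylic radical 12 and alkoxymethyl radical 11 to the acyclic O,S-acetal 10, which has only the two easy stereocentres and a styrene. The forward reaction must close 5-exo at C4, choose the C4 face under joint control of C2 and C3, and run in neutral medium. The polar version of the same cut (ionising the acetal carbon C5, Prins-type) is rejected. A 2-oxonia-Cope shift would break C2–C3 and move the charge next to ring A, scrambling both centres, and ring B would compete as a nucleophile.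

**10 ⇒ 7 + 8 (O1–C5).** C5 is brought in as a one-carbon electrophile that already carries the radical leaving group. Attaching C5 on the carbon side instead would mean a hydroxymethyl group at C4, which is the stereocentre problem itself. Compound 7 is a plain secondary alcohol and 8 is commercial. The forward O-alkylation must leave the C2–O bond untouched so that C2 is retained.

**7 ⇒ 6 + 2 (C4=C7').** The alkene is cut in the middle, so ring B enters late in its own fragment and cannot be confused with ring A. Carrying the styrene through the carbonyl addition would need a non-commercial α-aryl crotylmetal. Each of 6 and 2 holds one ring. The forward cross-metathesis must be cross-selective. E-geometry is expected but is erased later, because C7' is not stereogenic.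

**6 ⇒ 3 + 4 (C2–C3).** One bond formation between two commercial compounds creates both easy centres. An aldol route to the same pair would add redox and olefination steps. The forward reaction must be anti-selective and attack the Re face of 3.

**2 ⇒ 1 (C7'=CH2).** A Wittig methylenation turns the commercial aldehyde 1 into the metathesis partner. Nothing stereochemical is asked.

## Roads not taken

**Alternative 1:** (the obvious route) cut the C2–ring A bond and the C3–CH3 bond, keeping the ring as a lactone.
- Forward: the enantiopure β-benzylbutyrolactone A1 is methylated trans through its enolate to A2. An aryl-metal reagent carrying ring A adds to the carbonyl to give lactol A3, and ionic reduction (Et3SiH, BF3·OEt2) gives 13.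
- Why the chosen plan is better: the three stereocentres are set in three separate operations. A1 is not commercial and costs an auxiliary or asymmetric-hydrogenation sequence of several steps, so the count exceeds that of the chosen plan.
- The final reduction places a cation on C2 next to ring A in the presence of a Lewis acid, which is the condition the structure tolerates worst. Ring B is then positioned for six-ring closure, and only the C3 methyl group selects the hydride face.

**Alternative 2:** cut O1–C2.
- Forward: the benzylic alcohol of 1,4-diol A4 is ionised (acid, or as a para-quinone methide after deprotection) and the C5 hydroxyl captures C2, with 2,3-trans under control of C3.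
- Why the chosen plan is better: this closure forms one C–O bond and sets only the easiest centre. The C3/C4 pair, including the hard C4, still has to be built stepwise in the open chain.
- It runs through the same C2 cation with the same aryltetralin hazard. In the oxidative variant with free phenols, C2 and C7' are both para-hydroxybenzylic positions that an oxidant cannot tell apart.

**Alternative 3:** cut C3–C4.
- Forward: a secondary radical at C3, generated from the bromo cinnamyl ether A5, closes 5-exo onto the cinnamyl double bond.
- Why the chosen plan is better: this is a 3-oxahex-5-enyl radical with the methyl group on the radical carbon (position 1) and ring A on position 2. The chair-like model then predicts methyl/benzyl cis and ring A/benzyl trans, which is the 3,4-cis diastereomer A6 and not 13.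
- Moving the radical to C5 puts ring A on position 3 and methyl on position 4. The same model then favours the all-trans array, with both resident centres reinforcing each other.

Key step: step 5

Assumption: (R)-TRIP is taken to direct boronate 4 to the Re face of aryl aldehyde 3, as for simple aryl aldehydes in this reaction class; the (S)-acid is equally available should the sense be the opposite.
Assumption: 1, 3, 4 and 8 are taken as catalogue compounds.

## Steps

Step 1
Reactants: 1 4-(benzyloxy)-3,5-dimethoxybenzaldehyde
Product: 2 2-(benzyloxy)-5-ethenyl-1,3-dimethoxybenzene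
Conditions: MePPh3Br, KOtBu, THF, 0 °C to rt
Reagents that add atoms: methyltriphenylphosphonium bromide, C[P+](c1ccccc1)(c1ccccc1)c1ccccc1.[Br-]
Why: Wittig methylenation of a non-enolisable aromatic aldehyde with the unstabilised ylide; aryl ethers are inert and no stereocentre is involved.

Step 2
Reactants: 3 4-(benzyloxy)-3-methoxybenzaldehyde; 4 (E)-crotylboronic acid pinacol ester
Product: 6 (1R,2R)-1-[4-(benzyloxy)-3-methoxyphenyl]-2-methylbut-3-en-1-ol, via pinacol borate ester 5 (not isolated)
Conditions: (R)-TRIP (5 mol %), PhMe, −30 °C; aq. NaHCO3 work-up
Reagents that add atoms: none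
Why: Chiral-phosphoric-acid-catalysed crotylboration through a closed chair transition state: the E-geometry of 4 becomes the anti C2/C3 relationship and the catalyst pocket selects the Re face of 3, giving (1R,2R); hydrolysis of 5 on work-up releases 6.

Step 3
Reactants: 6 (1R,2R)-1-[4-(benzyloxy)-3-methoxyphenyl]-2-methylbut-3-en-1-ol; 2 2-(benzyloxy)-5-ethenyl-1,3-dimethoxybenzene
Product: 7 (1R,2R,3E)-1-[4-(benzyloxy)-3-methoxyphenyl]-4-[4-(benzyloxy)-3,5-dimethoxyphenyl]-2-methylbut-3-en-1-ol
Conditions: Hoveyda–Grubbs II (5 mol %), 2 (2.5 equiv), CH2Cl2, 40 °C
Reagents that add atoms: none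
Why: Olefin cross-metathesis of a styrene with a terminal alkene that is slow to homodimerise because of its allylic branch should be cross-selective and E under thermodynamic control; the free hydroxyl is tolerated and C2/C3 are not touched. The step is placed before sulfur is introduced so that the Ru catalyst is not slowed.

Step 4
Reactants: 7 (1R,2R,3E)-1-[4-(benzyloxy)-3-methoxyphenyl]-4-[4-(benzyloxy)-3,5-dimethoxyphenyl]-2-methylbut-3-en-1-ol; 8 chloromethyl phenyl sulfide
Product: 10 (phenylsulfanyl)methyl ether of 7, via sodium alkoxide 9 (not isolated)
Conditions: NaH, NaI (cat.), THF–DMF, 0 °C to rt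
Reagents that add atoms: none
Why: Williamson-type formation of a (phenylthio)methyl ether, a known hydroxyl derivatisation, helped by in situ halide exchange; only the O–H bond reacts, so C2 keeps its configuration, and benzyl ethers and the styrene are stable to NaH.

Step 5
Reactants: 10 (phenylsulfanyl)methyl ether of 7
Product: 13 (2R,3R,4R)-2-[4-(benzyloxy)-3-methoxyphenyl]-4-[4-(benzyloxy)-3,5-dimethoxybenzyl]-3-methyloxolane, via alkoxymethyl radical 11 (not isolated), via benzylic radical 12 (not isolated)
Conditions: Bu3SnH (syringe pump), AIBN, PhH, 80 °C, 0.01 M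
Reagents that add atoms: none
Why: The stannyl radical displaces the oxygen-stabilised radical 11 from sulfur of O,S-acetal 10; C5 of 11 adds to C4 of the styrene to give the ring-B-stabilised radical 12, which takes hydrogen from the stannane at C7' and carries the chain. The closest known reaction type is the cyclisation of alkoxymethyl radicals, generated from (phenylseleno)methyl or (phenylthio)methyl ethers of homoallylic alcohols, to 2,4-cis-oxolanes. The single ring closes 5-exo-trig (2-oxahex-5-enyl radical, C5 to C4); 6-endo attack at C7' would forgo benzylic stabilisation and is disfavoured kinetically and thermodynamically. The only new stereocentre, C4, is set in a chair-like transition state with ring A on C2 and the methyl group on C3 both pseudo-equatorial, which is possible because 10 is the anti isomer; a 3-substituent on such a radical directs the new side chain cis and a 4-substituent directs it trans, so both resident centres point to 2,4-cis/3,4-trans, that is (4R). Closure must outrun hydrogen transfer to 11, which the activated styrene acceptor and the low stationary stannane concentration secure. Fragmentation of 11 to formaldehyde and a benzylic radical is about thermoneutral with a high barrier and should not compete. The medium is neutral, so C2–O1 is not ionised: no epimerisation, no oxonia-Cope shift, no attack by ring B. C7' is not stereogenic, so alkene geometry and the face of the last hydrogen transfer do not matter.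

Step 6
Reactants: 13 (2R,3R,4R)-2-[4-(benzyloxy)-3-methoxyphenyl]-4-[4-(benzyloxy)-3,5-dimethoxybenzyl]-3-methyloxolane
Product: 14 (2R,3R,4R)-2-(4-hydroxy-3-methoxyphenyl)-4-(4-hydroxy-3,5-dimethoxybenzyl)-3-methyloxolane
Conditions: H2 (1 atm), 10% Pd/C, EtOAc, rt, stopped after uptake of 2 equiv
Reagents that add atoms: none
Why: Catalytic hydrogenolysis of aryl benzyl ethers (unhindered primary benzylic carbon, phenol as leaving group) should be much faster than that of the ring's secondary dialkyl benzylic ether, above all in a neutral aprotic solvent at 1 atm; no stereocentre is touched.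

## Compound list

1 | 4-(benzyloxy)-3,5-dimethoxybenzaldehyde | COc1cc(C=O)cc(OC)c1OCc1ccccc1 | starting material
2 | 2-(benzyloxy)-5-ethenyl-1,3-dimethoxybenzene | COc1cc(C=C)cc(OC)c1OCc1ccccc1 | intermediate
3 | 4-(benzyloxy)-3-methoxybenzaldehyde | COc1cc(C=O)ccc1OCc1ccccc1 | starting material
4 | 2-[(2E)-but-2-en-1-yl]-4,4,5,5-tetramethyl-1,3,2-dioxaborolane | C/C=C/CB1OC(C)(C)C(C)(C)O1 | starting material
5 | pinacol borate ester of 6 (not isolated) | COc1cc([C@H](OB2OC(C)(C)C(C)(C)O2)[C@H](C)C=C)ccc1OCc1ccccc1 | intermediate
6 | (1R,2R)-1-[4-(benzyloxy)-3-methoxyphenyl]-2-methylbut-3-en-1-ol | COc1cc([C@H](O)[C@H](C)C=C)ccc1OCc1ccccc1 | intermediate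
7 | (1R,2R,3E)-1-[4-(benzyloxy)-3-methoxyphenyl]-4-[4-(benzyloxy)-3,5-dimethoxyphenyl]-2-methylbut-3-en-1-ol | COc1cc([C@H](O)[C@H](C)/C=C/c2cc(OC)c(OCc3ccccc3)c(OC)c2)ccc1OCc1ccccc1 | intermediate
8 | chloromethyl phenyl sulfide | ClCSc1ccccc1 | starting material
9 | sodium alkoxide of 7 (not isolated) | COc1cc([C@H]([O-])[C@H](C)/C=C/c2cc(OC)c(OCc3ccccc3)c(OC)c2)ccc1OCc1ccccc1.[Na+] | intermediate
10 | (phenylsulfanyl)methyl ether of 7, (1R,2R,3E) | COc1cc([C@H](OCSc2ccccc2)[C@H](C)/C=C/c2cc(OC)c(OCc3ccccc3)c(OC)c2)ccc1OCc1ccccc1 | intermediate
11 | alkoxymethyl radical, C5 radical on O1 (not isolated) | COc1cc([C@H](O[CH2])[C@H](C)/C=C/c2cc(OC)c(OCc3ccccc3)c(OC)c2)ccc1OCc1ccccc1 | intermediate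
12 | cyclised benzylic radical at C7' (not isolated) | COc1cc([C@@H]2OC[C@H]([CH]c3cc(OC)c(OCc4ccccc4)c(OC)c3)[C@H]2C)ccc1OCc1ccccc1 | intermediate
13 | (2R,3R,4R)-2-[4-(benzyloxy)-3-methoxyphenyl]-4-[4-(benzyloxy)-3,5-dimethoxybenzyl]-3-methyloxolane | COc1cc([C@@H]2OC[C@H](Cc3cc(OC)c(OCc4ccccc4)c(OC)c3)[C@H]2C)ccc1OCc1ccccc1 | intermediate
14 | (2R,3R,4R)-2-(4-hydroxy-3-methoxyphenyl)-4-(4-hydroxy-3,5-dimethoxybenzyl)-3-methyloxolane | COc1cc([C@@H]2OC[C@H](Cc3cc(OC)c(O)c(OC)c3)[C@H]2C)ccc1O | target

## Step count and risks

Total steps: 6. Longest linear sequence: 5 (steps 2–6 from 3); step 1 is a one-step branch.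

**Step 5 (key step).**
- Risk: slow homolytic substitution at sulfur may let the chain die. Hydrogen transfer to the alkoxymethyl radical may precede closure. Facial discrimination at C4 may be incomplete at 80 °C.
- Fallback (silicon tether, from 7 back to 13): 7 is silylated with (bromomethyl)chlorodimethylsilane (Et3N, DMAP, CH2Cl2) to the (bromomethyl)dimethylsilyl ether F1, whose bromide is a far better radical source.
- Bu3SnH/AIBN closes 6-exo-trig onto C4, again giving the benzylic radical, through a true chair with three equatorial groups. This gives the 1,2-oxasilinane F2.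
- Tamao oxidation (H2O2, KF, KHCO3, THF–MeOH) gives the 1,4-diol F3. Selective sulfonylation of the primary hydroxyl (TsCl, Et3N, CH2Cl2, 0 °C) gives the primary tosylate F4.
- NaH in THF then closes O1–C5 in a 5-exo-tet Williamson reaction that leaves the C2–O bond intact, arriving at 13.

**Step 4.**
- Risk: O-alkylation of a hindered secondary benzylic alkoxide by a soft, weakly electrophilic chloride may be sluggish, with decomposition of the electrophile under the basic conditions.
- Fallback (decarboxylative radical generation, from 7 back to 13): 7 is alkylated with the much more reactive bromoacetic acid (NaH, THF) to the alkoxyacetic acid F5.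
- F5 is coupled with N-hydroxyphthalimide (DIC, DMAP cat., CH2Cl2) to the redox-active ester F6.
- Reductive photoredox fragmentation (Ru(bpy)3(PF6)2, Hantzsch ester, i-Pr2NEt, blue light) gives the same radical 11, which closes to 13. These conditions are reducing, so the electron-rich arenes and the styrene are not oxidised, and no tin is used.

**Step 3.**
- Risk: homodimerisation of the styrene partner may outrun cross-metathesis at the branched alkene, and ruthenium hydride species may shift the double bond.
- Fallback (C7'–ring B bond formation instead of C4=C7', from 6 back to 7): commercial 4-bromo-2,6-dimethoxyphenol is benzylated (BnBr, K2CO3, DMF) to the aryl bromide F7.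
- A Mizoroki–Heck arylation of the terminal alkene of 6 (Pd(OAc)2, P(o-tol)3, Et3N, DMF, 100 °C) follows. β-Hydride elimination toward C7' gives the conjugated E-styrene 7.

**Step 6.**
- Risk: hydrogenolytic opening of the ring at C2–O1 may set in once the para-phenol of ring A is free, and traces of sulfur or tin from step 5 may poison the catalyst.
- Fallback (single-electron reductive cleavage, from 13 back to 14): lithium naphthalenide in THF at −78 to −25 °C transfers electrons to the unsubstituted phenyl rings of the benzyl groups, which expel phenoxide.
- Rings A and B are too electron-rich to accept an electron and become more so as phenoxides, so C2–O1 should survive. The dilithium bisphenolate F8 is protonated with aq. NH4Cl to 14.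

**Step 2.**
- Risk: uncatalysed background addition to the aldehyde, or a poor fit of the electron-rich, ortho-oxygenated ring in the catalyst pocket, may erode the enantiomeric purity. Any Z-isomer in 4 erodes the anti selectivity.
- Fallback (no preformed organometallic, from 3 back to 6): iridium-catalysed transfer-hydrogenative carbonyl crotylation of 3 with but-3-en-2-yl acetate. Conditions are [Ir(cod)Cl]2, SEGPHOS in the antipode that gives (1R,2R), 4-cyano-3-nitrobenzoic acid, Cs2CO3, i-PrOH, THF, 90 °C.
- A chiral π-crotyliridium nucleophile adds anti-selectively. No new isolable compound is made.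

## Further compounds

F1 | step 5 | (bromomethyl)dimethylsilyl ether of 7 | COc1cc([C@H](O[Si](C)(C)CBr)[C@H](C)/C=C/c2cc(OC)c(OCc3ccccc3)c(OC)c2)ccc1OCc1ccccc1
F2 | step 5 | (4R,5R,6R)-6-[4-(benzyloxy)-3-methoxyphenyl]-4-[4-(benzyloxy)-3,5-dimethoxybenzyl]-2,2,5-trimethyl-1,2-oxasilinane | COc1cc([C@@H]2O[Si](C)(C)C[C@H](Cc3cc(OC)c(OCc4ccccc4)c(OC)c3)[C@H]2C)ccc1OCc1ccccc1
F3 | step 5 | (1R,2R,3R)-1-[4-(benzyloxy)-3-methoxyphenyl]-3-[4-(benzyloxy)-3,5-dimethoxybenzyl]-2-methylbutane-1,4-diol | COc1cc([C@H](O)[C@H](C)[C@H](CO)Cc2cc(OC)c(OCc3ccccc3)c(OC)c2)ccc1OCc1ccccc1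
F4 | step 5 | primary 4-methylbenzenesulfonate of F3 | COc1cc([C@H](O)[C@H](C)[C@H](COS(=O)(=O)c2ccc(C)cc2)Cc2cc(OC)c(OCc3ccccc3)c(OC)c2)ccc1OCc1ccccc1
F5 | step 4 | carboxymethyl ether of 7 (alkoxyacetic acid) | COc1cc([C@H](OCC(=O)O)[C@H](C)/C=C/c2cc(OC)c(OCc3ccccc3)c(OC)c2)ccc1OCc1ccccc1
F6 | step 4 | N-(acyloxy)phthalimide of F5 | COc1cc([C@H](OCC(=O)ON2C(=O)c3ccccc3C2=O)[C@H](C)/C=C/c2cc(OC)c(OCc3ccccc3)c(OC)c2)ccc1OCc1ccccc1
F7 | step 3 | 2-(benzyloxy)-5-bromo-1,3-dimethoxybenzene | COc1cc(Br)cc(OC)c1OCc1ccccc1
F8 | step 6 | dilithium bisphenolate of 14 | COc1cc([C@@H]2OC[C@H](Cc3cc(OC)c([O-])c(OC)c3)[C@H]2C)ccc1[O-].[Li+].[Li+]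
F0 | step 2 | none | none
A1 | alternative 1 | (4R)-4-[4-(benzyloxy)-3,5-dimethoxybenzyl]oxolan-2-one | O=C1OC[C@H](Cc2cc(OC)c(OCc3ccccc3)c(OC)c2)C1
A2 | alternative 1 | (3R,4R)-4-[4-(benzyloxy)-3,5-dimethoxybenzyl]-3-methyloxolan-2-one | O=C1OC[C@H](Cc2cc(OC)c(OCc3ccccc3)c(OC)c2)[C@H]1C
A3 | alternative 1 | (3R,4R)-2-[4-(benzyloxy)-3-methoxyphenyl]-4-[4-(benzyloxy)-3,5-dimethoxybenzyl]-3-methyloxolan-2-ol (anomers) | COc1cc(C2(O)OC[C@H](Cc3cc(OC)c(OCc4ccccc4)c(OC)c3)[C@H]2C)ccc1OCc1ccccc1
A4 | alternative 2 | (2R,3R)-1-[4-(benzyloxy)-3-methoxyphenyl]-3-[4-(benzyloxy)-3,5-dimethoxybenzyl]-2-methylbutane-1,4-diol (C1 epimers) | COc1cc(C(O)[C@H](C)[C@H](CO)Cc2cc(OC)c(OCc3ccccc3)c(OC)c2)ccc1OCc1ccccc1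
A5 | alternative 3 | 2-bromo-1-[4-(benzyloxy)-3-methoxyphenyl]propyl (E)-3-[4-(benzyloxy)-3,5-dimethoxyphenyl]prop-2-enyl ether, benzylic carbon configured as C2 of 13 | COc1cc([C@H](OC/C=C/c2cc(OC)c(OCc3ccccc3)c(OC)c2)C(C)Br)ccc1OCc1ccccc1
A6 | alternative 3 | (2R,3R,4S)-2-[4-(benzyloxy)-3-methoxyphenyl]-4-[4-(benzyloxy)-3,5-dimethoxybenzyl]-3-methyloxolane (3,4-cis isomer) | COc1cc([C@@H]2OC[C@@H](Cc3cc(OC)c(OCc4ccccc4)c(OC)c3)[C@H]2C)ccc1OCc1ccccc1
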